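**Retrosynthetic overview**
1. Target 11 ⇒ (S)-glycidyl ester 7 + "Ac⁺" + H2O: a new one-flask acetylative 1→2 acyl shift with hydrolysis. It forms the secondary ester C2–O bond with inversion, installs the sn-1 acetate and frees the sn-3 OH.
2. 7 ⇒ acid 5 + (R)-glycidol 6 (Mitsunobu, alkyl C–O bond).
3. 5 ⇒ ethyl ester 3 ⇒ dihydro-β-ionone 1 + triethyl phosphonoacetate 2 (HWE sets the E alkene, then saponification).
4. Rings: the trimethylcyclohexene comes with 1 and the oxirane with 6; no ring is built. The only ring formed is the transient 1,3-dioxolan-2-ylium of the key step, opened again in the same flask.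

Assumption: 1, 2, 6 and acetyl chloride 8 are bought; the target is read as 1-O-acetyl-2-O-acyl-sn-glycerol, (S) at C2, (E) at the enoate.

**Step 1**
Reactants: 1 dihydro-β-ionone [4-(2,6,6-trimethylcyclohex-1-en-1-yl)butan-2-one]; 2 triethyl phosphonoacetate
Product: 3 ethyl (2E)-3-methyl-5-(2,6,6-trimethylcyclohex-1-en-1-yl)pent-2-enoate
Conditions: NaH, THF, 0 °C → reflux; SiO2 chromatography (E/Z ca. 4:1 expected, minor Z removed)
Reagents that add atoms: triethyl phosphonoacetate (2), CCOC(=O)CP(=O)(OCC)OCC
Why: Horner–Wadsworth–Emmons olefination of a methyl ketone, where reversible addition favours the (E)-enoate with the larger chain trans to the ester.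

**Step 2**
Reactants: 3 ethyl (2E)-3-methyl-5-(2,6,6-trimethylcyclohex-1-en-1-yl)pent-2-enoate
Product: 5 (2E)-3-methyl-5-(2,6,6-trimethylcyclohex-1-en-1-yl)pent-2-enoic acid, via potassium carboxylate 4 (not isolated)
Conditions: KOH, EtOH/H2O, 60 °C; then 1 M HCl, 0 °C
Reagents that add atoms: potassium hydroxide, [K+].[OH-]
Why: Ordinary ester saponification (BAc2) followed by protonation, which leaves the trisubstituted (E)-alkene and the ring alkene untouched.

**Step 3**
Reactants: 5 (2E)-3-methyl-5-(2,6,6-trimethylcyclohex-1-en-1-yl)pent-2-enoic acid; 6 (R)-glycidol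
Product: 7 [(2S)-oxiran-2-yl]methyl (2E)-3-methyl-5-(2,6,6-trimethylcyclohex-1-en-1-yl)pent-2-enoate
Conditions: PPh3, DIAD, THF, 0 °C → rt
Reagents that add atoms: (R)-glycidol (6), OC[C@@H]1CO1
Why: Mitsunobu esterification, in which the carboxylate displaces the activated primary CH2–O of glycidol by SN2, so the oxirane stereocentre is untouched (R becomes S only through the CIP ranking) and the acid is never activated, which protects the E geometry.

**Step 4**
Reactants: 7 [(2S)-oxiran-2-yl]methyl (2E)-3-methyl-5-(2,6,6-trimethylcyclohex-1-en-1-yl)pent-2-enoate; 8 acetyl chloride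
Product: 11 (2S)-1-(acetyloxy)-3-hydroxypropan-2-yl (2E)-3-methyl-5-(2,6,6-trimethylcyclohex-1-en-1-yl)pent-2-enoate, via dioxolanylium triflate 9 (not isolated), via hemiorthoester 10 (not isolated)
Conditions: 8/AgOTf (1.05 equiv, premixed in CH2Cl2 at −40 °C, AgCl filtered off), 2,6-di-tert-butyl-4-methylpyridine (0.3 equiv), CH2Cl2, −78 °C; then THF/aq. NaOAc–AcOH (pH 5), −78 → 0 °C; boric acid-doped SiO2
Reagents that add atoms: acetyl chloride (8), CC(=O)Cl; water, O
Why: Proposed new method: acylium-triggered anchimeric oxirane opening with hydrolytic interception, in which acetyl triflate O-acetylates the epoxide oxygen (which becomes the non-nucleophilic sn-1 acetate and so cannot close to the achiral bicyclic orthoester that a silyl or metal Lewis acid would allow), the neighbouring enoate carbonyl opens the activated ring 5-exo at C2 with inversion to give cation 9, water adds at the cationic carbon, and hemiorthoester 10 collapses kinetically by expelling the primary oxygen, so the acyl group stays on the secondary oxygen, the original glycidol oxygen becomes the free primary OH, and the (S) centre is set by inversion (the descriptor stays S only because the ranking of the two CH2 arms is exchanged); the closest known reactions are the trifluoroacetic anhydride opening of glycidyl esters with 1→2 acyl shift through a dioxolanylium ion (which gives only an achiral 1,3-bis-trifluoroacetate), Woodward-type hydrolysis of 1,3-dioxolan-2-ylium ions, and the cyclic-orthoester method for acylating the more hindered hydroxyl of a 1,2-diol.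

**Compound list**
1 | dihydro-β-ionone, 4-(2,6,6-trimethylcyclohex-1-en-1-yl)butan-2-one | CC(=O)CCC1=C(C)CCCC1(C)C | starting material
2 | triethyl phosphonoacetate | CCOC(=O)CP(=O)(OCC)OCC | starting material
3 | ethyl (2E)-3-methyl-5-(2,6,6-trimethylcyclohex-1-en-1-yl)pent-2-enoate | CCOC(=O)/C=C(\C)CCC1=C(C)CCCC1(C)C | intermediate
4 | potassium (2E)-3-methyl-5-(2,6,6-trimethylcyclohex-1-en-1-yl)pent-2-enoate | [K+].[O-]C(=O)/C=C(\C)CCC1=C(C)CCCC1(C)C | intermediate (not isolated)
5 | (2E)-3-methyl-5-(2,6,6-trimethylcyclohex-1-en-1-yl)pent-2-enoic acid | OC(=O)/C=C(\C)CCC1=C(C)CCCC1(C)C | intermediate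
6 | (R)-glycidol, [(2R)-oxiran-2-yl]methanol | OC[C@@H]1CO1 | starting material
7 | [(2S)-oxiran-2-yl]methyl (2E)-3-methyl-5-(2,6,6-trimethylcyclohex-1-en-1-yl)pent-2-enoate | O=C(OC[C@@H]1CO1)/C=C(\C)CCC2=C(C)CCCC2(C)C | intermediate
8 | acetyl chloride | CC(=O)Cl | starting material
9 | (4R)-4-(acetoxymethyl)-2-[(1E)-2-methyl-4-(2,6,6-trimethylcyclohex-1-en-1-yl)but-1-en-1-yl]-1,3-dioxolan-2-ylium trifluoromethanesulfonate | CC(=O)OC[C@@H]1COC(/C=C(\C)CCC2=C(C)CCCC2(C)C)=[O+]1.[O-]S(=O)(=O)C(F)(F)F | intermediate (not isolated)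
10 | [(4R)-2-hydroxy-2-[(1E)-2-methyl-4-(2,6,6-trimethylcyclohex-1-en-1-yl)but-1-en-1-yl]-1,3-dioxolan-4-yl]methyl acetate (both C2 epimers) | CC(=O)OC[C@@H]1COC(O)(/C=C(\C)CCC2=C(C)CCCC2(C)C)O1 | intermediate (not isolated)
11 | (2S)-1-(acetyloxy)-3-hydroxypropan-2-yl (2E)-3-methyl-5-(2,6,6-trimethylcyclohex-1-en-1-yl)pent-2-enoate | CC(=O)OC[C@H](CO)OC(=O)/C=C(\C)CCC1=C(C)CCCC1(C)C | target

**Totals and risk**
Total step count: 4. Longest linear sequence: 4 steps (1 → 3 → 5 → 7 → 11).

Steps most likely to fail:

Step 4 (the proposed new step). The risks are C-acetylation of the tetrasubstituted ring alkene by acetyl triflate, 6-endo instead of 5-exo participation, collapse of 10 to the primary ester (the 1-acyl-3-acetyl isomer), and acyl migration of 11 on work-up. None of these paths leads to the enantiomer of 11, so they cost yield and not ee. The fallback uses known chemistry only, sets out from 5 and comes back to the route at 11. Commercial tert-butyldimethylsilyl (R)-glycidyl ether is opened at its terminal carbon by acetic acid (cat. (salen)Co(III)OAc, iPr2NEt, TBME, rt; C2 not touched) to give (2R)-3-[(tert-butyldimethylsilyl)oxy]-2-hydroxypropyl acetate F4. Carbodiimide esterification of this alcohol with 5 (DIC, cat. DMAP, CH2Cl2, 0 °C; retention at C2) gives (2R)-1-(acetyloxy)-3-[(tert-butyldimethylsilyl)oxy]propan-2-yl (2E)-3-methyl-5-(2,6,6-trimethylcyclohex-1-en-1-yl)pent-2-enoate F5. Buffered HF·pyridine (pyridine, THF, 0 °C) then removes the silyl group to give 11, purified on boric acid-doped silica.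

Step 1 (HWE on a methyl ketone). The E/Z ratio is only moderate and the isomers may separate poorly. The fallback sets out from 1 and comes back at 3 with the geometry fixed by syn-carbometalation instead of olefination. Kinetic deprotonation of 1 at the methyl group (LDA, THF, −78 °C) and trapping with diethyl chlorophosphate gives diethyl 4-(2,6,6-trimethylcyclohex-1-en-1-yl)but-1-en-2-yl phosphate F1. Further LDA (2.2 equiv, −78 °C → rt) eliminates phosphate to give 2-(but-3-yn-1-yl)-1,3,3-trimethylcyclohex-1-ene F2. Zirconium-catalysed methylalumination (Me3Al, Cp2ZrCl2, CH2Cl2, rt) gives by syn addition dimethyl[(1E)-2-methyl-4-(2,6,6-trimethylcyclohex-1-en-1-yl)but-1-en-1-yl]alane F3, which is quenched with ethyl chloroformate with retention to give 3 as the single (E) isomer.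

Step 3 (Mitsunobu on glycidol). The risks are oxirane opening by the betaine or hydrazide and difficult removal of Ph3PO from a sensitive epoxide. The fallback sets out from 5 and 6 and comes back at 7 by forming the acyl C–O bond instead of the alkyl C–O bond: carbodiimide acylation of 6 with 5 (DIC, cat. DMAP, CH2Cl2, 0 °C, chloride-free so the oxirane survives). It makes no new compound, F0.

**Further compounds**
F1 | step 1 | diethyl 4-(2,6,6-trimethylcyclohex-1-en-1-yl)but-1-en-2-yl phosphate | C=C(CCC1=C(C)CCCC1(C)C)OP(=O)(OCC)OCC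
F2 | step 1 | 2-(but-3-yn-1-yl)-1,3,3-trimethylcyclohex-1-ene | C#CCCC1=C(C)CCCC1(C)C
F3 | step 1 | dimethyl[(1E)-2-methyl-4-(2,6,6-trimethylcyclohex-1-en-1-yl)but-1-en-1-yl]alane | C[Al](C)/C=C(\C)CCC1=C(C)CCCC1(C)C
F0 | step 3 | none | none
F4 | step 4 | (2R)-3-[(tert-butyldimethylsilyl)oxy]-2-hydroxypropyl acetate | CC(=O)OC[C@@H](O)CO[Si](C)(C)C(C)(C)C
F5 | step 4 | (2R)-1-(acetyloxy)-3-[(tert-butyldimethylsilyl)oxy]propan-2-yl (2E)-3-methyl-5-(2,6,6-trimethylcyclohex-1-en-1-yl)pent-2-enoate | CC(=O)OC[C@H](CO[Si](C)(C)C(C)(C)C)OC(=O)/C=C(\C)CCC1=C(C)CCCC1(C)C
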